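**Analysis of the target**

The target 31 is a cis-fused decalin of the eremophilane type. Ring A (C1–C5, C10) carries the C3 angelate and the C4 methyl group (C15); ring B (C5–C10) carries the C8 ketone, flanked by the C7 isopropenyl group and the C9 angelate; the ring-fusion carbon C5 is quaternary and bears methyl C14. There are six stereocentres (C3, C4, C5, C7, C9, C10). With the two methyl groups taken as β, H10 is β (cis fusion), the C3 ester is α, and the C9 ester and the C7 isopropenyl group are β. In the chair–chair form with C14 axial on ring A, the substituents at C3, C4, C7 and C9 are all equatorial, so the two enolisable centres C7 and C9 already sit in their more stable configurations. The sensitive groups are the two (Z)-2-methylbut-2-enoates, which isomerise to tiglates, the β,γ-unsaturated ketone, whose alkene can move into conjugation, and the α-acyloxy ketone. The hard part is the quaternary C5 between the C4 and C10 stereocentres, with the two methyl groups cis and the rings cis-fused. The plan rests on one feature: C14 is a methyl group on a quaternary carbon, so it can be made from an exocyclic C5=C14 methylene by adding a hydrogen atom, and the resulting tertiary C5 radical can close ring B by bonding to C6 of a C8 vinyl ketone.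

**Retrosynthetic reasoning**

Ester C–O bonds at C3 and C9. The two angelates are cut first, giving diol 28 and angelic acid 29 (activated as mixed anhydride 30). Angelates do not survive strong base, fluoride base or nucleophilic catalysts without Z to E isomerisation, so they go on last, in one Yamaguchi esterification.

Silyl ethers and the isopropenyl group. Diol 28 comes from bis-silyl ether 27. The C11=C12 alkene of 27 is traced to tertiary carbinol 25, and the C7–C11 bond of 25 is cut to ketone 22 and acetone 23. C7 is the only unhindered α-carbon of 22, and the aldol places the new group equatorial; the dehydration must then remove a methyl hydrogen and not H7.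

C5–C6 bond (key disconnection). Cutting C5–C6 in 22 opens ring B and gives methylene vinyl ketone 19. This cut removes the quaternary centre and its methyl group together: in the forward direction H• adds to C14 of 19, radical 20 closes onto the enone, and radical 21 is reduced to 22. It is made here and not elsewhere because the donor alkene and the acceptor enone are polarity-matched, the C8 and C9 oxygens are already in place, and the three ring A stereocentres of 19 can steer the one new centre.

C7–C8 bond and the C8 oxidation level. Enone 19 comes from allylic alcohol 18, which is cut between C7 and C8 to aldehyde 16 and vinylmagnesium bromide 17. Aldehyde 16 comes from primary alcohol 15, and 15 from tris-silyl ether 14 by selective loss of the primary silyl group. The enone is made last in this sequence because it would not survive the methylenation or the Grignard step.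

C5=C14 bond. The methylene of 14 is traced to the C5 ketone of 13 (Petasis methylenation). The ketone is needed one stage earlier as the handle for the C9–C10 bond.

C9–C10 bond. Ketone 13 is the silyl ether of aldol adduct 12, which is cut to ring A ketone 8 and aldehyde 9. The forward aldol (through enolates 10 and 11) must set C10 trans to the C4 methyl group and C9 syn to the ring, which is the opposite of the usual outcome for a ring-locked E enolate; a titanium enolate is therefore chosen.

Ring A stereotriad. Ketone 8 comes from alcohol 7, its benzyl ether 6, alcohol 5 (through borane 4) and allylic ether 3, that is from allylic alcohol 2 and enone 1. One catalytic asymmetric reduction sets the carbinol centre of 2; this centre directs the hydroboration that fixes C3 and C4 and is then oxidised away to the C5 carbonyl.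

**Alternatives that were turned down**

Alternative 1: Both rings are cut at once, at C3–C4 and C5–C10, back to the open-chain trienone A1. In the forward direction the acetoxy diene C10=C1–C2=C3 of A1 would add to the C4=C5 alkene of its tigloyl ketone in an intramolecular Diels–Alder reaction through the C6–C9 tether, giving the cis-fused octalinone A2. In its favour, two rings, two C–C bonds and four stereocentres (C3, C4, C5, C10) arise in one step from an achiral chain, and the E geometry of the tigloyl unit encodes the cis relation of the methyl groups. On bond count and convergence it is stronger than the chosen plan. Against it, the dienophile is trisubstituted and must form a quaternary carbon, so the cycloaddition is slow; endo/exo and cis/trans fusion are not secured; and since A1 is achiral the absolute configuration has to come from a chiral catalyst on a difficult substrate. The oxidation pattern of A2 is also wrong: its carbonyl is at C6, where the target has CH2, and C8 and C9 are bare, so an oxygen transposition, a C9 oxidation and removal of the C1=C2 alkene would follow. The chosen route gives ring B with oxygen at C8 and C9 already correct and relies on substrate control from existing centres.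

Alternative 2: The C1–C10 bond is cut with a sacrificial C3–C8 bond added, leading back to the bridged carbinol A3. Its alkoxide would undergo an anionic oxy-Cope rearrangement to the cis-fused ketone enol ether A4. In its favour, the shift is concerted and stereospecific: the bridged framework fixes C5, C10 and the cis fusion with no facial question, and A4 has oxygen at C3 and at C8, with the enol ether ready for oxidation at C9. On certainty of the ring fusion it is stronger than a radical closure. Against it, the difficulty moves into A3: a regio- and enantioselective cycloaddition is needed for the bridgehead-methoxy bicycle, the vinyl group must then add syn to the ring alkene next to the C4 methyl centre, and C4 becomes epimerisable once the C3 ketone is released. C3 reduction, C9 oxidation and the whole C7 side chain still follow. The chosen route reaches its precursor from a simple monocycle of secured absolute configuration and creates the methyl group in the ring-closing step.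

Alternative 3: The C7–C8 bond is cut, leading back to the prenyl aldehyde A5. A Lewis-acid-promoted carbonyl-ene closure of A5 would form ring B and give the homoallylic alcohol A6. In its favour, this closure creates the isopropenyl group and the C7 centre as the ring forms, so it avoids the aldol and dehydration steps of the chosen route; on that point it is stronger. Against it, the quaternary C5 with methyl and prenyl groups, the hardest centre, must already be in A5 and is not addressed by the key step. A6 has no oxygen at C9; after oxidation at C8 the C9 hydroxyl would have to be introduced next to a ketone whose other α-hydrogen (H7) is more acidic and allylic, with the alkene ready to move into conjugation. The chosen route carries the C9 oxygen from the aldol step and forms the quaternary centre in the key step; it pays for this with a late isopropenyl installation.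

Key step: step 14

Remark: positions are numbered as in eremophilane (ring A = C1–C5 and C10, ring B = C5–C10, C14 on C5, C15 on C4); the face carrying both methyl groups is called β.
Remark: ring A is entered through enone 1 and not through 2-methylcyclohexane-1,3-dione, because that dione is enolised and offers no ketone for a clean asymmetric monoreduction.
Remark: 18 is carried as a mixture of C8 epimers; this centre is removed in step 13.

Step 1
Reactants: 1 2-methylcyclohex-2-en-1-one
Product: 2 (1R)-2-methylcyclohex-2-en-1-ol
Conditions: (S)-Me-CBS oxazaborolidine (10 mol %), BH3·SMe2, THF, −20 °C; MeOH, aq. work-up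
Reagents that add atoms: none
Why: Corey–Bakshi–Shibata reduction; the α-methyl-substituted alkenyl arm acts as the large group, so the (S)-catalyst should deliver hydride to give the (R)-carbinol, and 1,2-reduction is favoured over conjugate reduction at low temperature.

Step 2
Reactants: 2 (1R)-2-methylcyclohex-2-en-1-ol
Product: 3 {[(1R)-2-methylcyclohex-2-en-1-yl]oxymethyl}benzene (benzyl ether of 2)
Conditions: NaH, BnBr, Bu4NI (cat.), THF, 0 °C → rt
Reagents that add atoms: benzyl bromide, BrCc1ccccc1
Why: Williamson etherification; the benzyl ether survives hydroboration and silylation and can later be removed by hydrogenolysis without touching a silyl ether.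

Step 3
Reactants: 3 benzyl ether of 2
Product: 5 (1R,2S,3R)-3-(benzyloxy)-2-methylcyclohexan-1-ol, via alkylborane 4 (not isolated)
Conditions: BH3·SMe2, THF, 0 °C → rt; then NaOH, H2O2, H2O, 0 °C → rt
Reagents that add atoms: borane–dimethyl sulfide, [BH3-][S+](C)C (boron, only in 4); hydrogen peroxide, OO
Why: Hydroboration–oxidation; boron adds to the less substituted alkene carbon and, because allylic strain with the vinylic methyl holds the benzyloxy group pseudoaxial, on the face anti to it. Syn addition and oxidation with retention should leave the methyl group cis to the benzyloxy group and trans to the new hydroxyl.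

Step 4
Reactants: 5 (1R,2S,3R)-3-(benzyloxy)-2-methylcyclohexan-1-ol
Product: 6 {[(1R,2R,3R)-3-(benzyloxy)-2-methylcyclohexyl]oxy}(tert-butyl)dimethylsilane
Conditions: TBSCl, imidazole, DMF, rt
Reagents that add atoms: tert-butyldimethylsilyl chloride, CC(C)(C)[Si](C)(C)Cl
Why: Standard imidazole-promoted silylation of an equatorial secondary alcohol; no stereocentre is touched.

Step 5
Reactants: 6 silyl benzyl diether
Product: 7 (1R,2R,3R)-3-[(tert-butyldimethylsilyl)oxy]-2-methylcyclohexan-1-ol
Conditions: H2 (1 atm), Pd/C, EtOAc, rt
Reagents that add atoms: none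
Why: Hydrogenolysis of the benzyl ether; the silyl ether and the saturated ring are inert under neutral conditions.

Step 6
Reactants: 7 (1R,2R,3R)-3-[(tert-butyldimethylsilyl)oxy]-2-methylcyclohexan-1-ol
Product: 8 (2S,3R)-3-[(tert-butyldimethylsilyl)oxy]-2-methylcyclohexan-1-one
Conditions: Dess–Martin periodinane, NaHCO3, CH2Cl2, 0 °C → rt
Reagents that add atoms: none
Why: Dess–Martin oxidation under buffered conditions avoids β-elimination of the silyloxy group; the C2 methyl is already in the more stable trans (diequatorial) relation to it, so no epimerisation is expected.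

Step 7
Reactants: 8 (2S,3R)-3-[(tert-butyldimethylsilyl)oxy]-2-methylcyclohexan-1-one; 9 (tert-butyldimethylsilyloxy)acetaldehyde
Product: 12 (2S,3R,6R)-3-[(tert-butyldimethylsilyl)oxy]-6-[(1R)-2-[(tert-butyldimethylsilyl)oxy]-1-hydroxyethyl]-2-methylcyclohexan-1-one, via lithium enolate 10 (not isolated), via titanium enolate 11 (not isolated)
Conditions: LiN(iPr)2, THF, −78 °C; ClTi(OiPr)3, −78 → −40 °C; 9, −78 °C; aq. NH4Cl
Reagents that add atoms: LiN(iPr)2, [Li]N(C(C)C)C(C)C (lithium, only in 10); ClTi(OiPr)3, CC(C)O[Ti](Cl)(OC(C)C)OC(C)C (titanium triisopropoxide unit, only in 11)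
Why: Titanium enolate aldol addition; the amide base removes a proton from the less substituted C6 methylene, and triisopropoxytitanium enolates of cyclic ketones are known to give syn aldols where the lithium enolate follows the Zimmerman–Traxler course to anti. Axial bond formation on the enolate with methyl and silyloxy equatorial should place the new chain trans to the C2 methyl, so C10 and C9 (eremophilane numbering) are set together.

Step 8
Reactants: 12 aldol adduct
Product: 13 (2S,3R,6R)-6-[(1R)-1,2-bis[(tert-butyldimethylsilyl)oxy]ethyl]-3-[(tert-butyldimethylsilyl)oxy]-2-methylcyclohexan-1-one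
Conditions: TBSOTf, 2,6-lutidine, CH2Cl2, −78 °C
Reagents that add atoms: tert-butyldimethylsilyl trifluoromethanesulfonate, CC(C)(C)[Si](C)(C)OS(=O)(=O)C(F)(F)F
Why: Low-temperature silylation with a hindered base blocks retro-aldol cleavage and should not epimerise the axial C6 substituent.

Step 9
Reactants: 13 tris-silyl ketone
Product: 14 tert-butyl{[(1R,2R,4S)-4-[(1R)-1,2-bis[(tert-butyldimethylsilyl)oxy]ethyl]-2-methyl-3-methylidenecyclohexyl]oxy}dimethylsilane
Conditions: Cp2TiMe2, toluene, 70 °C, dark
Reagents that add atoms: Cp2TiMe2 (bis(cyclopentadienyl)dimethyltitanium), C[Ti](C)(C1C=CC=C1)C1C=CC=C1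
Why: Petasis methylenation; the titanium methylidene formed on heating is not basic, so the epimerisable centres on both sides of the hindered ketone and the β-silyloxy group are expected to survive.

Step 10
Reactants: 14 tris-silyl ether
Product: 15 (2R)-2-[(tert-butyldimethylsilyl)oxy]-2-[(1S,3R,4R)-4-[(tert-butyldimethylsilyl)oxy]-3-methyl-2-methylidenecyclohexyl]ethan-1-ol
Conditions: HF·pyridine, pyridine, THF, 0 °C
Reagents that add atoms: none
Why: Selective desilylation; the primary silyl ether is cleaved much faster than the two hindered secondary ones, and buffered acidic fluoride avoids 1,2-silyl migration.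

Step 11
Reactants: 15 primary alcohol
Product: 16 (2R)-2-[(tert-butyldimethylsilyl)oxy]-2-[(1S,3R,4R)-4-[(tert-butyldimethylsilyl)oxy]-3-methyl-2-methylidenecyclohexyl]acetaldehyde
Conditions: Dess–Martin periodinane, NaHCO3, CH2Cl2, 0 °C
Reagents that add atoms: none
Why: Dess–Martin oxidation gives the α-silyloxy aldehyde under buffered conditions that should not epimerise C9; the aldehyde is used crude.

Step 12
Reactants: 16 α-silyloxy aldehyde; 17 vinylmagnesium bromide
Product: 18 (1R,2RS)-1-[(tert-butyldimethylsilyl)oxy]-1-[(1S,3R,4R)-4-[(tert-butyldimethylsilyl)oxy]-3-methyl-2-methylidenecyclohexyl]but-3-en-2-ol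
Conditions: 17, THF, −78 °C; aq. NH4Cl
Reagents that add atoms: none
Why: Grignard addition to the aldehyde at low temperature; the new carbinol centre is formed as a mixture and is removed in the next step.

Step 13
Reactants: 18 allylic alcohol
Product: 19 (1R)-1-[(tert-butyldimethylsilyl)oxy]-1-[(1S,3R,4R)-4-[(tert-butyldimethylsilyl)oxy]-3-methyl-2-methylidenecyclohexyl]but-3-en-2-one
Conditions: Dess–Martin periodinane, NaHCO3, CH2Cl2, 0 °C
Reagents that add atoms: none
Why: Dess–Martin oxidation of the allylic alcohol gives the vinyl ketone without base; the enone is used at once to avoid oligomerisation.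

Step 14
Reactants: 19 methylene vinyl ketone
Product: 22 (1R,4aR,5R,6R,8aS)-1,6-bis[(tert-butyldimethylsilyl)oxy]-4a,5-dimethyloctahydronaphthalen-2(1H)-one, via tertiary C5 radical 20 (not isolated), via cyclised C7 radical 21 (not isolated)
Conditions: Fe(acac)3 (30 mol %), PhSiH3, EtOH/ethylene glycol, 60 °C, 0.01 M, degassed
Reagents that add atoms: none
Why: Metal-hydride hydrogen atom transfer radical conjugate cyclisation, the intramolecular form of the known iron-catalysed olefin–enone reductive coupling (a Giese-type addition). The trivalent iron hydride formed from Fe(acac)3 and PhSiH3 delivers a hydrogen atom to the terminal C14 of the electron-rich 1,1-disubstituted alkene and so gives the tertiary C5 radical 20. This nucleophilic radical adds to C6, the unsubstituted β-carbon of the vinyl ketone, and closes ring B in a 6-endo-trig mode through a chair-like transition state; the 5-exo alternative would mean attack on the enone α-carbon and is polarity-mismatched. The α-keto radical 21 is reduced by divalent iron to the enolate and protonated by ethanol. C5 is the only new stereocentre and is controlled by ring A: with the C4 methyl and C3 silyloxy groups equatorial the C10 side chain is axial on the α face, so C6 reaches C5 only from that face and the C14 methyl ends β, cis to C15, with a cis ring fusion. A trans-fused closure would need the ring-flipped chair and would build up a 1,3-diaxial contact between C14 and the C3 silyloxy group. The step needs hydrogen atom transfer to the methylene in preference to the enone and ring closure faster than reduction or isomerisation of the radical; the more reactive 1,1-disubstituted donor, the terminal acceptor and high dilution should secure both.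

Step 15
Reactants: 22 bis-silyloxy decalinone; 23 acetone
Product: 25 (1R,3R,4aR,5R,6R,8aS)-1,6-bis[(tert-butyldimethylsilyl)oxy]-3-(2-hydroxypropan-2-yl)-4a,5-dimethyloctahydronaphthalen-2(1H)-one, via lithium enolate 24 (not isolated)
Conditions: LiN(iPr)2, THF, −78 °C; 23, −78 °C; AcOH, −78 °C
Reagents that add atoms: LiN(iPr)2, [Li]N(C(C)C)C(C)C (lithium, only in 24)
Why: Kinetic aldol addition; the base removes a proton from the unhindered C7 methylene and not from the silyloxy-bearing C9 methine. Acetone should add on the convex β face, away from the axial C4 carbon of ring A, giving the equatorial and thermodynamically preferred adduct; the cold acidic quench prevents retro-aldol cleavage.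

Step 16
Reactants: 25 tertiary carbinol
Product: 27 (1R,3R,4aR,5R,6R,8aS)-1,6-bis[(tert-butyldimethylsilyl)oxy]-4a,5-dimethyl-3-(prop-1-en-2-yl)octahydronaphthalen-2(1H)-one, via chlorosulfite 26 (not isolated)
Conditions: SOCl2, pyridine, CH2Cl2, −30 → 0 °C
Reagents that add atoms: thionyl chloride, O=S(Cl)Cl (only in 26)
Why: Dehydration of a tertiary carbinol through its chlorosulfite (E2 with pyridine); loss of one of six methyl hydrogens is statistically and sterically favoured over the shielded H7, and the weak base at low temperature should avoid the enolisation that would move the alkene into conjugation.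

Step 17
Reactants: 27 bis-silyl ether
Product: 28 (1R,3R,4aR,5R,6R,8aS)-1,6-dihydroxy-4a,5-dimethyl-3-(prop-1-en-2-yl)octahydronaphthalen-2(1H)-one
Conditions: HF (48 % aq.), MeCN, 0 °C → rt
Reagents that add atoms: none
Why: Acidic fluoride cleaves both secondary silyl ethers; it is not basic, so the β,γ-unsaturated ketone and the C7 and C9 centres are not put at risk as they would be with Bu4NF.

Step 18
Reactants: 28 diol; 29 angelic acid
Product: 31 (1R,3R,4aR,5R,6R,8aS)-4a,5-dimethyl-2-oxo-3-(prop-1-en-2-yl)decahydronaphthalene-1,6-diyl bis[(2Z)-2-methylbut-2-enoate] (target), via mixed anhydride 30 (not isolated)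
Conditions: 29, 2,4,6-Cl3C6H2COCl, Et3N, toluene, rt; then 28, toluene, 80 °C
Reagents that add atoms: 2,4,6-trichlorobenzoyl chloride, O=C(Cl)c1c(Cl)cc(Cl)cc1Cl (only in 30)
Why: Yamaguchi esterification through the mixed anhydride without a nucleophilic catalyst, the usual way to acylate hindered alcohols with angelic acid while keeping the Z geometry (nucleophilic catalysts isomerise it to the tiglate by conjugate addition–elimination); both secondary hydroxyls are acylated.

**Compound list**

1 | 2-methylcyclohex-2-en-1-one | CC1=CCCCC1=O | starting material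
2 | (1R)-2-methylcyclohex-2-en-1-ol | O[C@H]1C(C)=CCCC1 | intermediate
3 | {[(1R)-2-methylcyclohex-2-en-1-yl]oxymethyl}benzene | C(O[C@H]1C(C)=CCCC1)c1ccccc1 | intermediate
4 | [(1R,2S,3R)-3-(benzyloxy)-2-methylcyclohexyl]borane | O(Cc1ccccc1)[C@H]1[C@@H](C)[C@H](B)CCC1 | intermediate
5 | (1R,2S,3R)-3-(benzyloxy)-2-methylcyclohexan-1-ol | O(Cc1ccccc1)[C@H]1[C@@H](C)[C@H](O)CCC1 | intermediate
6 | {[(1R,2R,3R)-3-(benzyloxy)-2-methylcyclohexyl]oxy}(tert-butyl)dimethylsilane | O(Cc1ccccc1)[C@H]1[C@@H](C)[C@H](O[Si](C)(C)C(C)(C)C)CCC1 | intermediate
7 | (1R,2R,3R)-3-[(tert-butyldimethylsilyl)oxy]-2-methylcyclohexan-1-ol | O[C@H]1[C@@H](C)[C@H](O[Si](C)(C)C(C)(C)C)CCC1 | intermediate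
8 | (2S,3R)-3-[(tert-butyldimethylsilyl)oxy]-2-methylcyclohexan-1-one | O=C1[C@@H](C)[C@H](O[Si](C)(C)C(C)(C)C)CCC1 | intermediate
9 | (tert-butyldimethylsilyloxy)acetaldehyde | CC(C)(C)[Si](C)(C)OCC=O | starting material
10 | lithium (5R,6S)-5-[(tert-butyldimethylsilyl)oxy]-6-methylcyclohex-1-en-1-olate | [Li]OC1=CCC[C@@H](O[Si](C)(C)C(C)(C)C)[C@@H]1C | intermediate
11 | {[(5R,6S)-5-[(tert-butyldimethylsilyl)oxy]-6-methylcyclohex-1-en-1-yl]oxy}tri(propan-2-yloxy)titanium | CC(C)O[Ti](OC(C)C)(OC(C)C)OC1=CCC[C@@H](O[Si](C)(C)C(C)(C)C)[C@@H]1C | intermediate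
12 | (2S,3R,6R)-3-[(tert-butyldimethylsilyl)oxy]-6-[(1R)-2-[(tert-butyldimethylsilyl)oxy]-1-hydroxyethyl]-2-methylcyclohexan-1-one | O=C1[C@@H](C)[C@H](O[Si](C)(C)C(C)(C)C)CC[C@@H]1[C@@H](O)CO[Si](C)(C)C(C)(C)C | intermediate
13 | (2S,3R,6R)-6-[(1R)-1,2-bis[(tert-butyldimethylsilyl)oxy]ethyl]-3-[(tert-butyldimethylsilyl)oxy]-2-methylcyclohexan-1-one | O=C1[C@@H](C)[C@H](O[Si](C)(C)C(C)(C)C)CC[C@@H]1[C@@H](O[Si](C)(C)C(C)(C)C)CO[Si](C)(C)C(C)(C)C | intermediate
14 | tert-butyl{[(1R,2R,4S)-4-[(1R)-1,2-bis[(tert-butyldimethylsilyl)oxy]ethyl]-2-methyl-3-methylidenecyclohexyl]oxy}dimethylsilane | C=C1[C@@H](C)[C@H](O[Si](C)(C)C(C)(C)C)CC[C@@H]1[C@@H](O[Si](C)(C)C(C)(C)C)CO[Si](C)(C)C(C)(C)C | intermediate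
15 | (2R)-2-[(tert-butyldimethylsilyl)oxy]-2-[(1S,3R,4R)-4-[(tert-butyldimethylsilyl)oxy]-3-methyl-2-methylidenecyclohexyl]ethan-1-ol | C=C1[C@@H](C)[C@H](O[Si](C)(C)C(C)(C)C)CC[C@@H]1[C@@H](O[Si](C)(C)C(C)(C)C)CO | intermediate
16 | (2R)-2-[(tert-butyldimethylsilyl)oxy]-2-[(1S,3R,4R)-4-[(tert-butyldimethylsilyl)oxy]-3-methyl-2-methylidenecyclohexyl]acetaldehyde | C=C1[C@@H](C)[C@H](O[Si](C)(C)C(C)(C)C)CC[C@@H]1[C@@H](O[Si](C)(C)C(C)(C)C)C=O | intermediate
17 | vinylmagnesium bromide | C=C[Mg]Br | starting material
18 | (1R,2RS)-1-[(tert-butyldimethylsilyl)oxy]-1-[(1S,3R,4R)-4-[(tert-butyldimethylsilyl)oxy]-3-methyl-2-methylidenecyclohexyl]but-3-en-2-ol | C=C1[C@@H](C)[C@H](O[Si](C)(C)C(C)(C)C)CC[C@@H]1[C@@H](O[Si](C)(C)C(C)(C)C)C(O)C=C | intermediate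
19 | (1R)-1-[(tert-butyldimethylsilyl)oxy]-1-[(1S,3R,4R)-4-[(tert-butyldimethylsilyl)oxy]-3-methyl-2-methylidenecyclohexyl]but-3-en-2-one | C=C1[C@@H](C)[C@H](O[Si](C)(C)C(C)(C)C)CC[C@@H]1[C@@H](O[Si](C)(C)C(C)(C)C)C(=O)C=C | intermediate
20 | tertiary C5 radical formed from 19 by hydrogen atom addition to the methylidene carbon | C[C]1[C@@H](C)[C@H](O[Si](C)(C)C(C)(C)C)CC[C@@H]1[C@@H](O[Si](C)(C)C(C)(C)C)C(=O)C=C | intermediate
21 | cyclised radical at C7 (α to the C8 carbonyl) with the skeleton of 22 | [CH]1C[C@@]2(C)[C@H](CC[C@@H](O[Si](C)(C)C(C)(C)C)[C@@H]2C)[C@@H](O[Si](C)(C)C(C)(C)C)C1=O | intermediate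
22 | (1R,4aR,5R,6R,8aS)-1,6-bis[(tert-butyldimethylsilyl)oxy]-4a,5-dimethyloctahydronaphthalen-2(1H)-one | C1C[C@@]2(C)[C@H](CC[C@@H](O[Si](C)(C)C(C)(C)C)[C@@H]2C)[C@@H](O[Si](C)(C)C(C)(C)C)C1=O | intermediate
23 | acetone | CC(C)=O | starting material
24 | lithium enolate of 22 (C7=C8) | [Li]OC1=CC[C@@]2(C)[C@H](CC[C@@H](O[Si](C)(C)C(C)(C)C)[C@@H]2C)[C@H]1O[Si](C)(C)C(C)(C)C | intermediate
25 | (1R,3R,4aR,5R,6R,8aS)-1,6-bis[(tert-butyldimethylsilyl)oxy]-3-(2-hydroxypropan-2-yl)-4a,5-dimethyloctahydronaphthalen-2(1H)-one | CC(C)(O)[C@H]1C[C@@]2(C)[C@H](CC[C@@H](O[Si](C)(C)C(C)(C)C)[C@@H]2C)[C@@H](O[Si](C)(C)C(C)(C)C)C1=O | intermediate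
26 | chlorosulfite ester of the tertiary hydroxyl of 25 | CC(C)(OS(=O)Cl)[C@H]1C[C@@]2(C)[C@H](CC[C@@H](O[Si](C)(C)C(C)(C)C)[C@@H]2C)[C@@H](O[Si](C)(C)C(C)(C)C)C1=O | intermediate
27 | (1R,3R,4aR,5R,6R,8aS)-1,6-bis[(tert-butyldimethylsilyl)oxy]-4a,5-dimethyl-3-(prop-1-en-2-yl)octahydronaphthalen-2(1H)-one | C=C(C)[C@H]1C[C@@]2(C)[C@H](CC[C@@H](O[Si](C)(C)C(C)(C)C)[C@@H]2C)[C@@H](O[Si](C)(C)C(C)(C)C)C1=O | intermediate
28 | (1R,3R,4aR,5R,6R,8aS)-1,6-dihydroxy-4a,5-dimethyl-3-(prop-1-en-2-yl)octahydronaphthalen-2(1H)-one | C=C(C)[C@H]1C[C@@]2(C)[C@H](CC[C@@H](O)[C@@H]2C)[C@@H](O)C1=O | intermediate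
29 | angelic acid, (2Z)-2-methylbut-2-enoic acid | C/C=C(/C)C(=O)O | starting material
30 | (2Z)-2-methylbut-2-enoic 2,4,6-trichlorobenzoic anhydride | C/C=C(/C)C(=O)OC(=O)c1c(Cl)cc(Cl)cc1Cl | intermediate
31 | (1R,3R,4aR,5R,6R,8aS)-4a,5-dimethyl-2-oxo-3-(prop-1-en-2-yl)decahydronaphthalene-1,6-diyl bis[(2Z)-2-methylbut-2-enoate] (CNP0174755.1) | C=C(C)[C@H]1C[C@@]2(C)[C@H](CC[C@@H](OC(=O)/C(C)=C\C)[C@@H]2C)[C@@H](OC(=O)/C(C)=C\C)C1=O | target

**Step count and risks**

Total step count: 18. Longest linear sequence: 18 steps (1 → 31); 9, 17, 23 and 29 are commercial and enter directly.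

Least certain steps:

Step 14 (key step). The most likely failure is hydrogen atom transfer or hydride conjugate reduction at the vinyl ketone before the methylene is engaged, together with oligomerisation of the enone, because both alkenes of 19 react with the same reagent; closure to the trans-fused isomer is a lesser concern. The fallback generates the same radical without a hydride reagent; it sets out from 13 and returns at 22. Methyl addition to the C5 carbonyl of 13 (MeMgBr, CeCl3, THF, −78 °C) would give the tertiary carbinol F1 as either C5 epimer, which is acceptable because this centre becomes planar later. Buffered HF·pyridine frees the primary hydroxyl to give the diol F2, and Swern oxidation gives the hydroxy aldehyde, which should rest as the lactol F3. Excess 17 opens the lactol to the vinyl carbinol diol F4, and MnO2 oxidises only the allylic carbinol to the hydroxy enone F5. Acylation of the tertiary hydroxyl with N-phthalimidoyl chlorooxalate gives the N-phthalimidoyl oxalate F6. Visible-light photoredox reduction (Ru(bpy)3(PF6)2, Hantzsch ester, blue light) fragments F6 with loss of two CO2 to radical 20, which closes through 21 to 22.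

Step 7. The likely failure is loss of simple diastereoselectivity (anti in place of syn at C9/C10), since the ring-locked E enolate prefers the anti course in a closed transition state, or partial epimerisation of the axial chain at C10. The fallback uses an open transition state under chelation control; it sets out from 8 and returns at 15. Trapping of enolate 10 with Me3SiCl gives the trimethylsilyl enol ether F7. A Mukaiyama aldol of F7 with (4-methoxybenzyloxy)acetaldehyde and TiCl4 at −78 °C, in which the aldehyde is held as a five-membered chelate, should give the syn adduct F8. Silylation (TBSOTf, 2,6-lutidine) gives the C9 silyl ether F9, Petasis methylenation gives the methylidene compound F10, and DDQ removes the 4-methoxybenzyl group to give 15.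

Step 9. The likely failure is incomplete conversion of the hindered, doubly α-branched ketone, or epimerisation next to the carbonyl during prolonged heating. The fallback is a two-stage Peterson olefination; it sets out from 13 and returns at 14. Me3SiCH2Li with CeCl3 adds to hindered, enolisable ketones at −78 °C and would give the β-hydroxysilane F11; KH in THF then eliminates it to 14.

Step 16. The likely failure is loss of regiocontrol, with elimination toward C7 giving the conjugated isopropylidene ketone, because H7 is acidified by the carbonyl. The fallback sets out from 25 and returns at 27. The crude dehydration mixture is isomerised completely with DBU to the conjugated isopropylidene ketone F12. KOtBu in THF/t-BuOH converts F12 into the extended potassium dienolate F13, and inverse quench into cold aqueous acetic acid protonates it kinetically at C7 from the axial direction, which is the known deconjugation of α-alkylidene ketones and gives 27.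

Step 18. The likely failure is isomerisation during the slow acylation of the hindered C9 hydroxyl, either of the angelate to the tiglate or of the isopropenyl group into conjugation with the ketone. The fallback changes the order so that the acylation is run before the β,γ-unsaturated ketone exists; it sets out from 25 and returns at 31. Desilylation of 25 (aq. HF, MeCN) gives the triol F14. Yamaguchi esterification with 30 acylates the two secondary hydroxyls and leaves the tertiary one, giving the bis-angelate carbinol F15. SOCl2 and pyridine at −30 °C then dehydrate F15 through its chlorosulfite F16 to 31.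

**Further compounds**

F1 | step 14 | tertiary carbinol from methyl addition to the C5 carbonyl of 13 (either C5 epimer) | CC1(O)[C@@H](C)[C@H](O[Si](C)(C)C(C)(C)C)CC[C@@H]1[C@@H](O[Si](C)(C)C(C)(C)C)CO[Si](C)(C)C(C)(C)C
F2 | step 14 | diol from F1 with free primary C8 hydroxyl and tertiary C5 hydroxyl | CC1(O)[C@@H](C)[C@H](O[Si](C)(C)C(C)(C)C)CC[C@@H]1[C@@H](O[Si](C)(C)C(C)(C)C)CO
F3 | step 14 | five-membered lactol (C8 hemiacetal closed by the C5 oxygen) | CC1(O2)[C@@H](C)[C@H](O[Si](C)(C)C(C)(C)C)CC[C@@H]1[C@@H](O[Si](C)(C)C(C)(C)C)C2O
F4 | step 14 | diol with C8 vinyl carbinol and tertiary C5 hydroxyl | CC1(O)[C@@H](C)[C@H](O[Si](C)(C)C(C)(C)C)CC[C@@H]1[C@@H](O[Si](C)(C)C(C)(C)C)C(O)C=C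
F5 | step 14 | C5-hydroxy vinyl ketone | CC1(O)[C@@H](C)[C@H](O[Si](C)(C)C(C)(C)C)CC[C@@H]1[C@@H](O[Si](C)(C)C(C)(C)C)C(=O)C=C
F6 | step 14 | N-phthalimidoyl oxalate of the tertiary hydroxyl of F5 | CC1(OC(=O)C(=O)ON2C(=O)c3ccccc3C2=O)[C@@H](C)[C@H](O[Si](C)(C)C(C)(C)C)CC[C@@H]1[C@@H](O[Si](C)(C)C(C)(C)C)C(=O)C=C
F7 | step 7 | tert-butyldimethyl{[(1R,2S)-2-methyl-3-[(trimethylsilyl)oxy]cyclohex-3-en-1-yl]oxy}silane (trimethylsilyl enol ether of 8) | C[Si](C)(C)OC1=CCC[C@@H](O[Si](C)(C)C(C)(C)C)[C@@H]1C
F8 | step 7 | (2S,3R,6R)-3-[(tert-butyldimethylsilyl)oxy]-6-[(1R)-1-hydroxy-2-[(4-methoxybenzyl)oxy]ethyl]-2-methylcyclohexan-1-one | O=C1[C@@H](C)[C@H](O[Si](C)(C)C(C)(C)C)CC[C@@H]1[C@@H](O)COCc1ccc(OC)cc1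
F9 | step 7 | C9 tert-butyldimethylsilyl ether of F8 | O=C1[C@@H](C)[C@H](O[Si](C)(C)C(C)(C)C)CC[C@@H]1[C@@H](O[Si](C)(C)C(C)(C)C)COCc1ccc(OC)cc1
F10 | step 7 | C5-methylidene compound from F9 (4-methoxybenzyl ether of 15) | C=C1[C@@H](C)[C@H](O[Si](C)(C)C(C)(C)C)CC[C@@H]1[C@@H](O[Si](C)(C)C(C)(C)C)COCc1ccc(OC)cc1
F11 | step 9 | β-hydroxysilane from (trimethylsilyl)methyl addition to the C5 carbonyl of 13 (either C5 epimer) | C[Si](C)(C)CC1(O)[C@@H](C)[C@H](O[Si](C)(C)C(C)(C)C)CC[C@@H]1[C@@H](O[Si](C)(C)C(C)(C)C)CO[Si](C)(C)C(C)(C)C
F12 | step 16 | (1R,4aR,5R,6R,8aS)-1,6-bis[(tert-butyldimethylsilyl)oxy]-4a,5-dimethyl-3-(propan-2-ylidene)octahydronaphthalen-2(1H)-one | CC(C)=C1C[C@@]2(C)[C@H](CC[C@@H](O[Si](C)(C)C(C)(C)C)[C@@H]2C)[C@@H](O[Si](C)(C)C(C)(C)C)C1=O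
F13 | step 16 | potassium dienolate of F12 (C7=C8 enolate bearing the isopropenyl group) | C=C(C)C=1C[C@@]2(C)[C@H](CC[C@@H](O[Si](C)(C)C(C)(C)C)[C@@H]2C)[C@@H](O[Si](C)(C)C(C)(C)C)C=1[O-].[K+]
F14 | step 18 | (1R,3R,4aR,5R,6R,8aS)-1,6-dihydroxy-3-(2-hydroxypropan-2-yl)-4a,5-dimethyloctahydronaphthalen-2(1H)-one | CC(C)(O)[C@H]1C[C@@]2(C)[C@H](CC[C@@H](O)[C@@H]2C)[C@@H](O)C1=O
F15 | step 18 | 1,6-bis[(2Z)-2-methylbut-2-enoate] of F14 | CC(C)(O)[C@H]1C[C@@]2(C)[C@H](CC[C@@H](OC(=O)/C(C)=C\C)[C@@H]2C)[C@@H](OC(=O)/C(C)=C\C)C1=O
F16 | step 18 | chlorosulfite ester of the tertiary hydroxyl of F15 | CC(C)(OS(=O)Cl)[C@H]1C[C@@]2(C)[C@H](CC[C@@H](OC(=O)/C(C)=C\C)[C@@H]2C)[C@@H](OC(=O)/C(C)=C\C)C1=O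
A1 | alternative 1 | (1E,3E,9E)-9-methyl-8-oxoundeca-1,3,9-trien-1-yl acetate | CC(=O)O/C=C/C=C/CCCC(=O)/C(C)=C/C
A2 | alternative 1 | cis-fused 3α-acetoxy-4β,5β-dimethyl-Δ1-octalin-6-one | C1C(=O)[C@@]2(C)[C@H](C=C[C@@H](OC(C)=O)[C@@H]2C)CC1
A3 | alternative 2 | 1-methoxy-3,4-dimethyl-2-vinylbicyclo[2.2.2]oct-5-en-2-ol (vinyl and 3-methyl syn to the ring alkene) | CO[C@@]12CC[C@@](C)(C=C1)[C@@H](C)[C@@]2(O)C=C
A4 | alternative 2 | cis-fused 4β,5β-dimethyl decalin-3-one with C8 methyl enol ether (C8=C9) | C1C[C@@]2(C)[C@H](CCC(=O)[C@@H]2C)C=C1OC
A5 | alternative 3 | ring A acetaldehyde with quaternary C5 bearing methyl and prenyl, 3α-silyloxy, 4β-methyl | CC(C)=CC[C@@]1(C)[C@H](CC[C@@H](O[Si](C)(C)C(C)(C)C)[C@@H]1C)CC=O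
A6 | alternative 3 | cis-decalin with 7-isopropenyl, 8-hydroxyl and 3α-silyloxy groups | C=C(C)[C@H]1C[C@@]2(C)[C@H](CC[C@@H](O[Si](C)(C)C(C)(C)C)[C@@H]2C)C[C@@H]1O
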